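**Retrosynthetic overview**

1. The dearomatized ring comes last: twofold C-prenylation at C5 of a 7-acyl-4,6-dihydroxy-2,3-dihydrobenzofuran (alkylative dearomatization of an acylphloroglucinol).
2. The 3-methylbutanoyl group enters at C7 by bromine–lithium exchange and Weinreb acylation; the two bromines flanking the ether oxygen are bought in with 4,6-dibromoresorcinol.
3. Key disconnection: the C3a–C3 bond of the dihydrofuran. Enabling feature: the carbinol oxygen, CMe2, C2 and C3 of the target are a 1,3-related chain (O–CMe2–C2–C3) and can be carried as a 2,2-dimethyloxetane ring on the aryl ether oxygen. An ortho aryllithium opens its CH2–O bond (strain release), which closes the dihydrofuran and unveils the 2-hydroxypropan-2-yl group.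
4. The C2 stereocenter comes from methyl (S)-glycerate by Mitsunobu inversion; CMe2OH by MeMgBr; the oxetane by Williamson closure.
5. Ring order: benzene ring (bought) → oxetane (temporary) → dihydrofuran (key step, oxetane consumed) → dearomatized cyclohexadienone.

Key step: step 7

Remark: the target is an enolized β-triketone; the 4-keto/6-enol tautomer of the given SMILES is taken as the form to be made, and benzofuran numbering (O1, C2, C3, C3a, C4 to C7, C7a) is used throughout.

**Route**

Step 1
Reactants: 1 4,6-dibromobenzene-1,3-diol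
Product: 2 1,5-bis(benzyloxy)-2,4-dibromobenzene
Conditions: BnBr (2.2 equiv), K2CO3, DMF, 60 °C
Reagents that add atoms: benzyl bromide, BrCc1ccccc1
Why: Williamson ether synthesis: both phenoxides, made more acidic by the ortho bromines, are benzylated on oxygen, and no stereocenter is involved.

Step 2
Reactants: 2 1,5-bis(benzyloxy)-2,4-dibromobenzene
Product: 5 3,5-bis(benzyloxy)-2,6-dibromophenol, via aryllithium 3 (not isolated), via arylboronate 4 (not isolated)
Conditions: LiN(i-Pr)2 (1.1 equiv), THF, −78 °C; B(OMe)3, −78 °C → rt; then AcOH, 30% aq. H2O2, 0 °C → rt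
Reagents that add atoms: hydrogen peroxide, OO
Why: Deprotonative lithiation at the C–H flanked by the two bromines (the most acidic ring position; an amide base does not undergo bromine–lithium exchange, and the aryllithium is kept at −78 °C to avoid aryne formation), followed by borylation and oxidative hydroxylation of the arylboronate, should give the phenol with unambiguous regiochemistry; no stereocenter is involved.

Step 3
Reactants: 6 methyl (2S)-2,3-dihydroxypropanoate
Product: 7 methyl (2S)-3-[(tert-butyldimethylsilyl)oxy]-2-hydroxypropanoate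
Conditions: TBSCl (1.05 equiv), imidazole, CH2Cl2, 0 °C
Reagents that add atoms: tert-butyldimethylsilyl chloride, CC(C)(C)[Si](C)(C)Cl
Why: Silyl ether formation, selective for the primary hydroxyl over the less nucleophilic secondary hydroxyl of the α-hydroxy ester; the (S) center is not touched.

Step 4
Reactants: 5 3,5-bis(benzyloxy)-2,6-dibromophenol; 7 methyl (2S)-3-[(tert-butyldimethylsilyl)oxy]-2-hydroxypropanoate
Product: 8 methyl (2R)-2-[3,5-bis(benzyloxy)-2,6-dibromophenoxy]-3-[(tert-butyldimethylsilyl)oxy]propanoate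
Conditions: PPh3, DIAD, toluene, 0 °C → rt
Reagents that add atoms: none
Why: Mitsunobu etherification: the acidic 2,6-dibromophenol displaces the alkoxyphosphonium ion in an SN2 reaction at the ester α-carbon with inversion, which sets the future C2 stereocenter as (R).

Step 5
Reactants: 8 methyl (2R)-2-[3,5-bis(benzyloxy)-2,6-dibromophenoxy]-3-[(tert-butyldimethylsilyl)oxy]propanoate
Product: 10 (2R)-2-[3,5-bis(benzyloxy)-2,6-dibromophenoxy]-3-methylbutane-1,3-diol, via silyl ether carbinol 9 (not isolated)
Conditions: MeMgBr (3.5 equiv), THF, −20 → 0 °C; then 1 M aq. HCl, MeOH, rt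
Reagents that add atoms: methylmagnesium bromide, C[Mg]Br
Why: Double Grignard addition to the ester (faster than α-deprotonation, so the stereocenter should not epimerize, and aryl bromides are inert to MeMgBr) builds the tertiary carbinol, and the acidic work-up cleaves the primary silyl ether; the descriptor stays (R) because the carbinol carbon takes the CIP rank of the ester carbon.

Step 6
Reactants: 10 (2R)-2-[3,5-bis(benzyloxy)-2,6-dibromophenoxy]-3-methylbutane-1,3-diol
Product: 12 (3R)-3-[3,5-bis(benzyloxy)-2,6-dibromophenoxy]-2,2-dimethyloxetane, via primary tosylate 11 (not isolated)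
Conditions: TsCl (1.05 equiv), Et3N, DMAP (cat.), CH2Cl2, 0 °C; then NaH (1.5 equiv), THF, 0 → 40 °C
Reagents that add atoms: none
Why: Selective sulfonylation of the primary alcohol followed by intramolecular Williamson etherification by the tertiary alkoxide (4-exo-tet, helped by the gem-dimethyl effect) should give the oxetane; the stereocenter is not a reacting center and stays (R).

Step 7
Reactants: 12 (3R)-3-[3,5-bis(benzyloxy)-2,6-dibromophenoxy]-2,2-dimethyloxetane
Product: 14 2-[(2R)-4,6-bis(benzyloxy)-7-bromo-2,3-dihydro-1-benzofuran-2-yl]propan-2-ol, via aryllithium 13 (not isolated)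
Conditions: n-BuLi (1.05 equiv), THF, −78 °C; BF3·OEt2 (1.1 equiv), −78 → −40 °C; then H2O
Reagents that add atoms: none
Why: Proposed new method: bromine–lithium exchange at one of the two equivalent C–Br bonds gives aryllithium 13, whose sp2 carbanion attacks the oxetane CH2 carbon from the side opposite its C–O bond once BF3 is bound to the ring oxygen, so that release of the four-membered-ring strain drives formation of the C3a–C3 bond and sets free the tertiary alkoxide of the 2-hydroxypropan-2-yl group in the same event. The closest known reaction types are the Parham cyclization (an aryllithium displacing a tethered alkyl halide or opening a tethered epoxide), the BF3-promoted opening of oxetanes by organolithium reagents, and the intramolecular opening of 3-substituted oxetanes by heteroatom nucleophiles on a two-atom tether, which has the same ring topology. The dihydrofuran ring closes in the 5-exo-tet mode, the breaking C–O bond lying outside the new ring. No stereocenter is created: C2 is the former oxetane C3, none of its bonds is made or broken, and it stays (R). The step needs attack at the CH2 and not at the quaternary CMe2 carbon of the oxetane, which the SN2 mechanism secures, and exchange of only one bromine, which one equivalent of n-BuLi at −78 °C and the equivalence of the two bromines secure, so that the second bromine remains as the handle for step 9.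

Step 8
Reactants: 15 3-methylbutanoyl chloride; 16 N,O-dimethylhydroxylamine hydrochloride
Product: 17 N-methoxy-N,3-dimethylbutanamide
Conditions: Et3N (2.2 equiv), CH2Cl2, 0 °C → rt
Reagents that add atoms: none
Why: N-Acylation of the amine by the acid chloride (Schotten–Baumann-type amide formation) gives the Weinreb amide; no stereocenter is involved.

Step 9
Reactants: 14 2-[(2R)-4,6-bis(benzyloxy)-7-bromo-2,3-dihydro-1-benzofuran-2-yl]propan-2-ol; 17 N-methoxy-N,3-dimethylbutanamide
Product: 20 1-[(2R)-4,6-bis(benzyloxy)-2-(2-hydroxypropan-2-yl)-2,3-dihydro-1-benzofuran-7-yl]-3-methylbutan-1-one, via dilithio species 18 (not isolated), via tetrahedral adduct 19 (not isolated)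
Conditions: n-BuLi (2.1 equiv), THF, −78 °C; then 17, −78 → 0 °C; then cold 1 M aq. HCl
Reagents that add atoms: none
Why: After deprotonation of the carbinol, bromine–lithium exchange places the carbanion at C7 only, and the Weinreb ketone synthesis through the chelated tetrahedral adduct should stop at the ketone; C2 is untouched.

Step 10
Reactants: 20 1-[(2R)-4,6-bis(benzyloxy)-2-(2-hydroxypropan-2-yl)-2,3-dihydro-1-benzofuran-7-yl]-3-methylbutan-1-one
Product: 21 1-[(2R)-4,6-dihydroxy-2-(2-hydroxypropan-2-yl)-2,3-dihydro-1-benzofuran-7-yl]-3-methylbutan-1-one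
Conditions: H2 (1 atm), Pd/C (10 wt% palladium on carbon), EtOAc/MeOH, rt
Reagents that add atoms: none
Why: Catalytic hydrogenolysis of the two benzyl aryl ethers; the electron-rich, hydrogen-bonded aryl ketone and the tertiary alcohol should not be reduced under these mild conditions, and C2 is untouched.

Step 11
Reactants: 21 1-[(2R)-4,6-dihydroxy-2-(2-hydroxypropan-2-yl)-2,3-dihydro-1-benzofuran-7-yl]-3-methylbutan-1-one; 22 1-bromo-3-methylbut-2-ene
Product: 24 (2R)-6-hydroxy-2-(2-hydroxypropan-2-yl)-7-(3-methylbutanoyl)-5,5-bis(3-methylbut-2-en-1-yl)-2,3-dihydro-1-benzofuran-4(5H)-one, via monoprenyl phenol 23 (not isolated)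
Conditions: 22 (2.5 equiv), KOH (3 equiv), H2O, 0 °C → rt; then 1 M aq. HCl
Reagents that add atoms: none
Why: Alkylative dearomatization of an acylphloroglucinol: C5 is the only unsubstituted ring carbon and lies between two phenoxide oxygens, so two successive C-prenylations (favoured over O-alkylation in water) should occur there, the second one giving the enolized triketone that cannot rearomatize, while the remote C2 center is untouched.

**Compound list**

1 | 4,6-dibromobenzene-1,3-diol | Oc1cc(O)c(Br)cc1Br | starting material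
2 | 1,5-bis(benzyloxy)-2,4-dibromobenzene | Brc1cc(Br)c(OCc2ccccc2)cc1OCc1ccccc1 | intermediate
3 | [3,5-bis(benzyloxy)-2,6-dibromophenyl]lithium | [Li]c1c(Br)c(OCc2ccccc2)cc(OCc2ccccc2)c1Br | intermediate
4 | dimethyl [3,5-bis(benzyloxy)-2,6-dibromophenyl]boronate | COB(OC)c1c(Br)c(OCc2ccccc2)cc(OCc2ccccc2)c1Br | intermediate
5 | 3,5-bis(benzyloxy)-2,6-dibromophenol | Oc1c(Br)c(OCc2ccccc2)cc(OCc2ccccc2)c1Br | intermediate
6 | methyl (2S)-2,3-dihydroxypropanoate | COC(=O)[C@@H](O)CO | starting material
7 | methyl (2S)-3-[(tert-butyldimethylsilyl)oxy]-2-hydroxypropanoate | COC(=O)[C@@H](O)CO[Si](C)(C)C(C)(C)C | intermediate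
8 | methyl (2R)-2-[3,5-bis(benzyloxy)-2,6-dibromophenoxy]-3-[(tert-butyldimethylsilyl)oxy]propanoate | COC(=O)[C@H](Oc1c(Br)c(OCc2ccccc2)cc(OCc2ccccc2)c1Br)CO[Si](C)(C)C(C)(C)C | intermediate
9 | (3R)-3-[3,5-bis(benzyloxy)-2,6-dibromophenoxy]-4-[(tert-butyldimethylsilyl)oxy]-2-methylbutan-2-ol | CC(C)(O)[C@H](Oc1c(Br)c(OCc2ccccc2)cc(OCc2ccccc2)c1Br)CO[Si](C)(C)C(C)(C)C | intermediate
10 | (2R)-2-[3,5-bis(benzyloxy)-2,6-dibromophenoxy]-3-methylbutane-1,3-diol | CC(C)(O)[C@H](Oc1c(Br)c(OCc2ccccc2)cc(OCc2ccccc2)c1Br)CO | intermediate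
11 | (2R)-2-[3,5-bis(benzyloxy)-2,6-dibromophenoxy]-3-hydroxy-3-methylbutyl 4-methylbenzenesulfonate | Cc1ccc(cc1)S(=O)(=O)OC[C@@H](Oc1c(Br)c(OCc2ccccc2)cc(OCc2ccccc2)c1Br)C(C)(C)O | intermediate
12 | (3R)-3-[3,5-bis(benzyloxy)-2,6-dibromophenoxy]-2,2-dimethyloxetane | CC1(C)OC[C@H]1Oc1c(Br)c(OCc2ccccc2)cc(OCc2ccccc2)c1Br | intermediate
13 | {4,6-bis(benzyloxy)-3-bromo-2-[(3R)-2,2-dimethyloxetan-3-yl]oxyphenyl}lithium | [Li]c1c(OCc2ccccc2)cc(OCc2ccccc2)c(Br)c1O[C@@H]1COC1(C)C | intermediate
14 | 2-[(2R)-4,6-bis(benzyloxy)-7-bromo-2,3-dihydro-1-benzofuran-2-yl]propan-2-ol | CC(C)(O)[C@H]1Cc2c(OCc3ccccc3)cc(OCc3ccccc3)c(Br)c2O1 | intermediate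
15 | 3-methylbutanoyl chloride | CC(C)CC(Cl)=O | starting material
16 | N,O-dimethylhydroxylamine hydrochloride | CNOC.Cl | starting material
17 | N-methoxy-N,3-dimethylbutanamide | CC(C)CC(=O)N(C)OC | intermediate
18 | lithium 2-[(2R)-4,6-bis(benzyloxy)-7-lithio-2,3-dihydro-1-benzofuran-2-yl]propan-2-olate | CC(C)(O[Li])[C@H]1Cc2c(OCc3ccccc3)cc(OCc3ccccc3)c([Li])c2O1 | intermediate
19 | dilithium salt of 1-[(2R)-4,6-bis(benzyloxy)-2-(2-hydroxypropan-2-yl)-2,3-dihydro-1-benzofuran-7-yl]-1-[methoxy(methyl)amino]-3-methylbutan-1-ol (both epimers at the new carbon) | CC(C)(O[Li])[C@H]1Cc2c(OCc3ccccc3)cc(OCc3ccccc3)c(C(O[Li])(CC(C)C)N(C)OC)c2O1 | intermediate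
20 | 1-[(2R)-4,6-bis(benzyloxy)-2-(2-hydroxypropan-2-yl)-2,3-dihydro-1-benzofuran-7-yl]-3-methylbutan-1-one | CC(C)(O)[C@H]1Cc2c(OCc3ccccc3)cc(OCc3ccccc3)c(C(=O)CC(C)C)c2O1 | intermediate
21 | 1-[(2R)-4,6-dihydroxy-2-(2-hydroxypropan-2-yl)-2,3-dihydro-1-benzofuran-7-yl]-3-methylbutan-1-one | CC(C)(O)[C@H]1Cc2c(O)cc(O)c(C(=O)CC(C)C)c2O1 | intermediate
22 | 1-bromo-3-methylbut-2-ene | CC(C)=CCBr | starting material
23 | 1-[(2R)-4,6-dihydroxy-2-(2-hydroxypropan-2-yl)-5-(3-methylbut-2-en-1-yl)-2,3-dihydro-1-benzofuran-7-yl]-3-methylbutan-1-one | CC(C)(O)[C@H]1Cc2c(O)c(CC=C(C)C)c(O)c(C(=O)CC(C)C)c2O1 | intermediate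
24 | (2R)-6-hydroxy-2-(2-hydroxypropan-2-yl)-7-(3-methylbutanoyl)-5,5-bis(3-methylbut-2-en-1-yl)-2,3-dihydro-1-benzofuran-4(5H)-one | CC(C)=CCC1(CC=C(C)C)C(=O)C2=C(O[C@@H](C(C)(C)O)C2)C(C(=O)CC(C)C)=C1O | target

**Step count**

Total step count: 11. Longest linear sequence: 9 steps (steps 1, 2, 4, 5, 6, 7, 9, 10, 11).

**Steps most likely to fail, with fallbacks**

Step 7 (proposed new method). What may go wrong: the aryllithium is protonated before it reaches the oxetane, or the Lewis acid ionizes the oxetane at its quaternary carbon instead of activating the CH2–O bond for displacement. The fallback uses known chemistry, sets out from diol 10 and comes back to the route at 14. The primary alcohol of 10 is converted to the bromide under Appel conditions (CBr4, PPh3, CH2Cl2, 0 °C), which should give (3S)-3-[3,5-bis(benzyloxy)-2,6-dibromophenoxy]-4-bromo-2-methylbutan-2-ol F1 (same spatial arrangement as 10; the descriptor changes only because CH2Br outranks the carbinol carbon). Treatment of this with n-BuLi (2.1 equiv, THF, −100 → −78 °C) forms the lithium alkoxide and then exchanges one aryl bromine. The resulting aryllithium should displace the primary bromide in a classical Parham cycloalkylation (5-exo-tet), much faster than the lithium alkoxide could close an oxetane, and aqueous work-up should give 14.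

Step 11. What may go wrong: O-prenylation competes with C-prenylation, or the reaction stops after the first C-prenylation. The fallback sets out from 21 and comes back at target 24; it delivers both prenyl groups by sigmatropic rearrangement instead of enolate alkylation. Both phenols of 21 are alkylated with 3-chloro-3-methylbut-1-yne (CuCl2 cat., DBU, MeCN, 0 °C), which should give 1-[(2R)-2-(2-hydroxypropan-2-yl)-4,6-bis[(2-methylbut-3-yn-2-yl)oxy]-2,3-dihydro-1-benzofuran-7-yl]-3-methylbutan-1-one F2. Semihydrogenation (H2, Pd/CaCO3 poisoned with Pb(OAc)2, quinoline, EtOAc) should give 1-[(2R)-2-(2-hydroxypropan-2-yl)-4,6-bis[(2-methylbut-3-en-2-yl)oxy]-2,3-dihydro-1-benzofuran-7-yl]-3-methylbutan-1-one F3. Heating this in toluene at 110 °C should bring about two successive aromatic Claisen rearrangements. C5 is the only free ortho position of either ether (C3a and C7 are substituted), so both 3-methylbut-2-enyl groups should arrive there, and the second rearrangement gives the dienone, which tautomerizes to 24.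

Step 9. What may go wrong: the hindered aryllithium, flanked by two oxygen substituents, abstracts an α-proton from the enolizable amide instead of adding to it, which returns the debrominated arene. The fallback sets out from 14 and comes back at 20; it replaces acyl substitution by carbonyl addition and oxidation. The dianion from 14 (n-BuLi, 2.1 equiv, THF, −78 °C) is added to the more electrophilic 3-methylbutanal, which should give 1-[(2R)-4,6-bis(benzyloxy)-2-(2-hydroxypropan-2-yl)-2,3-dihydro-1-benzofuran-7-yl]-3-methylbutan-1-ol F4 as a mixture of epimers at the new carbinol carbon. Dess–Martin periodinane (CH2Cl2, rt) should then oxidize the secondary benzylic alcohol, leaving the tertiary one, to give ketone 20.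

**Further compounds**

F1 | step 7 | (3S)-3-[3,5-bis(benzyloxy)-2,6-dibromophenoxy]-4-bromo-2-methylbutan-2-ol | CC(C)(O)[C@H](Oc1c(Br)c(OCc2ccccc2)cc(OCc2ccccc2)c1Br)CBr
F2 | step 11 | 1-[(2R)-2-(2-hydroxypropan-2-yl)-4,6-bis[(2-methylbut-3-yn-2-yl)oxy]-2,3-dihydro-1-benzofuran-7-yl]-3-methylbutan-1-one | CC(C)(O)[C@H]1Cc2c(OC(C)(C)C#C)cc(OC(C)(C)C#C)c(C(=O)CC(C)C)c2O1
F3 | step 11 | 1-[(2R)-2-(2-hydroxypropan-2-yl)-4,6-bis[(2-methylbut-3-en-2-yl)oxy]-2,3-dihydro-1-benzofuran-7-yl]-3-methylbutan-1-one | CC(C)(O)[C@H]1Cc2c(OC(C)(C)C=C)cc(OC(C)(C)C=C)c(C(=O)CC(C)C)c2O1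
F4 | step 9 | 1-[(2R)-4,6-bis(benzyloxy)-2-(2-hydroxypropan-2-yl)-2,3-dihydro-1-benzofuran-7-yl]-3-methylbutan-1-ol (both epimers at the carbinol carbon) | CC(C)(O)[C@H]1Cc2c(OCc3ccccc3)cc(OCc3ccccc3)c(C(O)CC(C)C)c2O1
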